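Everything rests on making ring B, the benzene ring of the 2,2-dimethylchromene, from a 2-pyrone. In the target, C4a, C8a, C8 and C7 of ring B carry the pyran carbon, the pyran oxygen, the hindered phloroglucinol-type aryl group and hydrogen. The same array sits on C3 to C6 of a 5-aryl-4-hydroxy-2-pyrone once it is annulated with prenal. A Diels-Alder reaction of this pyranopyrone with methyl propiolate, followed by loss of CO2, adds only C5 and C6. One operation therefore delivers the aromatic ring, the congested biaryl and the C6 ester from which flavone 1 grows. Flavone 2 is then built on the unmasked symmetric resorcinol.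

Key step: step 7

Assumption: the target string carries no descriptor for the C8-C8'' biaryl axis, which has one ortho hydrogen, so the axis is treated as configurationally undefined and no stereocentre has to be set.
Locants: chromene atoms are O1, C2, C3, C4, C4a, C5 to C8 and C8a (ring B = C4a to C8a); atoms of flavone 2 carry a double prime (its 4-hydroxyphenyl ring a triple prime).
Design remark: the aryl group of the cycloaddition precursor keeps two small, heat-stable methoxymethyl ethers on the oxygens next to the biaryl bond and a methyl ether on the para oxygen. The methyl ether blocks ring closure to the C6''-linked isomer. It ends up peri to the C4'' carbonyl, the one position from which a methyl group leaves under chelation control.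

Step 1
Reactants: 1 5-methoxyresorcinol; 2 chloromethyl methyl ether
Product: 3 1-methoxy-3,5-bis(methoxymethoxy)benzene
Conditions: NaH (2.4 equiv), DMF, 0 °C; then 2 (2.3 equiv), 0 °C to rt
Reagents that add atoms: chloromethyl methyl ether (2), COCCl
Why: Williamson-type O-alkylation of the bis-phenoxide with the hard electrophile 2 should give the bis-acetal, whose OCH2OMe groups later direct the lithiation and withstand base and heat.

Step 2
Reactants: 3 1-methoxy-3,5-bis(methoxymethoxy)benzene; 4 ethylene oxide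
Product: 6 2-[4-methoxy-2,6-bis(methoxymethoxy)phenyl]ethan-1-ol, via aryllithium 5 (not isolated)
Conditions: n-BuLi (1.1 equiv), THF, 0 °C, 1 h; then 4 (3 equiv, THF solution), -78 °C to rt; H2O
Reagents that add atoms: ethylene oxide (4), C1CO1; n-butyllithium, [Li]CCCC (lithium of 5 only)
Why: Directed ortho-metalation should take place at the C-H flanked by the two chelating OCH2OMe groups, which are stronger directors than OMe, and aryllithium 5 then opens the epoxide by SN2 attack to place the two-carbon arm on the future biaryl carbon.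

Step 3
Reactants: 6 2-[4-methoxy-2,6-bis(methoxymethoxy)phenyl]ethan-1-ol
Product: 8 [4-methoxy-2,6-bis(methoxymethoxy)phenyl]acetic acid, via arylacetaldehyde 7 (not isolated)
Conditions: 2,2,6,6-tetramethylpiperidin-1-oxyl (TEMPO, 20 mol %), PhI(OAc)2 (2.5 equiv), MeCN-H2O 1:1, rt
Reagents that add atoms: water, O
Why: TEMPO/PhI(OAc)2 oxidation (oxoammonium catalysis) takes the primary alcohol to aldehyde 7, whose hydrate is oxidised on to the acid in a weakly acidic medium that spares the acetals and the electron-rich ring.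

Step 4
Reactants: 8 [4-methoxy-2,6-bis(methoxymethoxy)phenyl]acetic acid; 9 potassium ethyl malonate
Product: 11 ethyl 4-[4-methoxy-2,6-bis(methoxymethoxy)phenyl]-3-oxobutanoate, via acyl imidazolide 10 (not isolated)
Conditions: 1,1'-carbonyldiimidazole (1.2 equiv), THF, rt; then 9 (2 equiv), MgCl2 (2 equiv), Et3N (3 equiv), MeCN, rt to 40 °C; aq. NH4Cl
Reagents that add atoms: potassium ethyl malonate (9), CCOC(=O)CC(=O)[O-].[K+]; 1,1'-carbonyldiimidazole, O=C(n1ccnc1)n1ccnc1 (imidazolyl group of 10 only)
Why: Masamune-Brooks homologation, in which acyl imidazolide 10 C-acylates the magnesium enolate of the malonate half-ester and the adduct decarboxylates to the beta-keto ester under near-neutral conditions.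

Step 5
Reactants: 11 ethyl 4-[4-methoxy-2,6-bis(methoxymethoxy)phenyl]-3-oxobutanoate; 12 ethyl formate
Product: 14 4-hydroxy-5-[4-methoxy-2,6-bis(methoxymethoxy)phenyl]-2H-pyran-2-one, via formyl keto ester 13 (not isolated)
Conditions: LiN(i-Pr)2 (3.3 equiv), THF, -78 to 0 °C; 12 (3 equiv), -78 °C to rt; AcOH; then 1,8-diazabicyclo[5.4.0]undec-7-ene (DBU, 1.2 equiv), PhMe, 80 °C
Reagents that add atoms: ethyl formate (12), CCOC=O
Why: The beta-keto ester dianion reacts at its more basic benzylic gamma carbon in a crossed Claisen formylation, and the chelated Z-enol 13 then lactonises onto the ester under DBU (the usual closure of 3,5-dioxo esters to 4-hydroxy-2-pyrones), which leaves pyrone C6 unsubstituted.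

Step 6
Reactants: 14 4-hydroxy-5-[4-methoxy-2,6-bis(methoxymethoxy)phenyl]-2H-pyran-2-one; 15 3-methylbut-2-enal
Product: 17 8-[4-methoxy-2,6-bis(methoxymethoxy)phenyl]-2,2-dimethyl-2H,5H-pyrano[4,3-b]pyran-5-one, via 1-oxatriene 16 (not isolated)
Conditions: 15 (2 equiv), ethylenediammonium diacetate (10 mol %), 1,2-dichloroethane, 60 °C
Reagents that add atoms: 3-methylbut-2-enal (15), CC(C)=CC=O
Why: Formal [3+3] annulation known for 4-hydroxy-2-pyrones and beta,beta-disubstituted enals, in which Knoevenagel condensation at pyrone C3 gives 1-oxatriene 16 and reversible oxa-6pi electrocyclisation onto the C4 oxygen leads to the more stable 2-pyrone-fused 2H-pyran.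

Step 7
Reactants: 17 8-[4-methoxy-2,6-bis(methoxymethoxy)phenyl]-2,2-dimethyl-2H,5H-pyrano[4,3-b]pyran-5-one; 18 methyl propiolate
Product: 20 methyl 8-[4-methoxy-2,6-bis(methoxymethoxy)phenyl]-2,2-dimethyl-2H-chromene-6-carboxylate, via bridged lactone 19 (not isolated)
Conditions: 18 (15 equiv), 2,6-di-tert-butyl-4-methylphenol (5 mol %), o-xylene, sealed tube, 160 °C
Reagents that add atoms: methyl propiolate (18), C#CC(=O)OC
Why: Proposed new method: the 2-pyrone half of 17 should serve as the diene of a concerted thermal [4+2] cycloaddition in which pyrone C3 (C4a of 17) bonds to the unsubstituted alkyne carbon and pyrone C6 (C7 of 17) to the ester-bearing carbon, giving the bridged 2-oxabicyclo[2.2.2]octadienone 19. Retro-[4+2] loss of CO2 from 19 is fast at this temperature and irreversible, so ring B is closed by an intermolecular cycloaddition/cycloreversion pair that forms C4a-C5 and C6-C7 and leaves the ring aromatic. The closest known reaction type is the Diels-Alder/decarboxylation of 4-alkoxy-2-pyrones with propiolates or acetylenedicarboxylates to benzoates; its use on a 2H,5H-pyrano[4,3-b]pyran-5-one, which turns the fused 2H-pyran into a chromene, has not been shown. The two bridgehead stereocentres of 19 arise as a racemate and are erased on aromatisation, so no stereocontrol is required. Regioselectivity is required and is secured by the enol-ether oxygen on pyrone C4 and the ring oxygen on C6, which both polarise the diene towards C3 so that it pairs with the electrophilic beta carbon of 18, and by sterics, since the fully substituted C3 meets the CH terminus; the ester therefore ends para to O1. Site selectivity for the pyrone diene over the 2H-pyran diene C3=C4-C4a=C8a is expected because that diene ends in a fully substituted carbon wedged between the aryl group and the gem-dimethyl carbon.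

Step 8
Reactants: 20 methyl 8-[4-methoxy-2,6-bis(methoxymethoxy)phenyl]-2,2-dimethyl-2H-chromene-6-carboxylate; 21 1-[2,4-bis(benzyloxy)-6-hydroxyphenyl]ethan-1-one
Product: 22 1-[2,4-bis(benzyloxy)-6-hydroxyphenyl]-3-{8-[4-methoxy-2,6-bis(methoxymethoxy)phenyl]-2,2-dimethyl-2H-chromen-6-yl}propane-1,3-dione
Conditions: 21 (1.2 equiv), LiN(SiMe3)2 (4 equiv), THF, -78 to 0 °C; then 20, rt to 50 °C; AcOH
Reagents that add atoms: 1-[2,4-bis(benzyloxy)-6-hydroxyphenyl]ethan-1-one (21), CC(=O)c1c(O)cc(OCc2ccccc2)cc1OCc1ccccc1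
Why: Crossed Claisen condensation of the dilithiated o-hydroxyacetophenone with the non-enolisable aryl ester gives directly the 1,3-diketone that a Baker-Venkataraman rearrangement would deliver, and it is driven by deprotonation of the product.

Step 9
Reactants: 22 1-[2,4-bis(benzyloxy)-6-hydroxyphenyl]-3-{8-[4-methoxy-2,6-bis(methoxymethoxy)phenyl]-2,2-dimethyl-2H-chromen-6-yl}propane-1,3-dione
Product: 23 5,7-bis(benzyloxy)-2-[8-(2,6-dihydroxy-4-methoxyphenyl)-2,2-dimethyl-2H-chromen-6-yl]-4H-chromen-4-one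
Conditions: conc. HCl (cat.), MeOH-THF, 60 °C
Reagents that add atoms: none
Why: Acid-catalysed cyclodehydration of the o-hydroxyaryl 1,3-diketone closes the chromone of flavone 1 while acetal exchange with methanol removes both methoxymethyl groups, conditions that benzyl and methyl ethers and 2,2-dimethylchromenes of flavonoids tolerate.

Step 10
Reactants: 24 1-[4-(benzyloxy)phenyl]ethan-1-one; 25 diethyl carbonate
Product: 26 ethyl 3-[4-(benzyloxy)phenyl]-3-oxopropanoate
Conditions: NaH (2.5 equiv), 25 (3 equiv), THF, reflux; AcOH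
Reagents that add atoms: diethyl carbonate (25), CCOC(=O)OCC
Why: Claisen-type C-ethoxycarbonylation of the ketone enolate with a carbonate, driven by formation of the stabilised beta-keto ester enolate.

Step 11
Reactants: 23 5,7-bis(benzyloxy)-2-[8-(2,6-dihydroxy-4-methoxyphenyl)-2,2-dimethyl-2H-chromen-6-yl]-4H-chromen-4-one; 26 ethyl 3-[4-(benzyloxy)phenyl]-3-oxopropanoate
Product: 28 8-{6-[5,7-bis(benzyloxy)-4-oxo-4H-chromen-2-yl]-2,2-dimethyl-2H-chromen-8-yl}-2-[4-(benzyloxy)phenyl]-7-hydroxy-5-methoxy-4H-chromen-4-one, via C-acyl diketone 27 (not isolated)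
Conditions: 26 (3 equiv), Ph2O, 240 °C, argon sweep (EtOH and H2O distil off)
Reagents that add atoms: ethyl 3-[4-(benzyloxy)phenyl]-3-oxopropanoate (26), CCOC(=O)CC(=O)c1ccc(OCc2ccccc2)cc1
Why: Mentzer pyrone synthesis (the uncatalysed thermal flavone synthesis from phloroglucinol-type phenols and aroylacetates), in which 26 loses ethanol to an aroylketene that C-acylates one of the two equivalent free ring positions and diketone 27 cyclodehydrates through its only ortho hydroxyl, the one next to the biaryl bond, because the other ortho oxygen is a methyl ether, which fixes the C8'' linkage.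

Step 12
Reactants: 28 8-{6-[5,7-bis(benzyloxy)-4-oxo-4H-chromen-2-yl]-2,2-dimethyl-2H-chromen-8-yl}-2-[4-(benzyloxy)phenyl]-7-hydroxy-5-methoxy-4H-chromen-4-one
Product: 29 8-[6-(5,7-dihydroxy-4-oxo-4H-chromen-2-yl)-2,2-dimethyl-2H-chromen-8-yl]-5,7-dihydroxy-2-(4-hydroxyphenyl)-4H-chromen-4-one (CNP0135272.0)
Conditions: BCl3 (10 equiv, 1 M in CH2Cl2), pentamethylbenzene (10 equiv), CH2Cl2, -78 to 0 °C; then H2O
Reagents that add atoms: none
Why: Lewis-acid ether cleavage, in which BCl3 removes the three aryl benzyl groups in the cold with pentamethylbenzene as a non-basic cation trap and takes off the single methyl group by chelation to the peri C4'' carbonyl, while the chromene alkene sits on an electron-poor ring and is kept at or below 0 °C.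

Compound list
1 | 5-methoxyresorcinol | COc1cc(O)cc(O)c1 | starting material
2 | chloromethyl methyl ether | COCCl | starting material
3 | 1-methoxy-3,5-bis(methoxymethoxy)benzene | COCOc1cc(OC)cc(OCOC)c1 | intermediate
4 | ethylene oxide | C1CO1 | starting material
5 | [4-methoxy-2,6-bis(methoxymethoxy)phenyl]lithium | [Li]c1c(OCOC)cc(OC)cc1OCOC | intermediate
6 | 2-[4-methoxy-2,6-bis(methoxymethoxy)phenyl]ethan-1-ol | OCCc1c(OCOC)cc(OC)cc1OCOC | intermediate
7 | [4-methoxy-2,6-bis(methoxymethoxy)phenyl]acetaldehyde | O=CCc1c(OCOC)cc(OC)cc1OCOC | intermediate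
8 | [4-methoxy-2,6-bis(methoxymethoxy)phenyl]acetic acid | OC(=O)Cc1c(OCOC)cc(OC)cc1OCOC | intermediate
9 | potassium ethyl malonate | CCOC(=O)CC(=O)[O-].[K+] | starting material
10 | 1-{[4-methoxy-2,6-bis(methoxymethoxy)phenyl]acetyl}imidazole | O=C(Cc1c(OCOC)cc(OC)cc1OCOC)n1ccnc1 | intermediate
11 | ethyl 4-[4-methoxy-2,6-bis(methoxymethoxy)phenyl]-3-oxobutanoate | CCOC(=O)CC(=O)Cc1c(OCOC)cc(OC)cc1OCOC | intermediate
12 | ethyl formate | CCOC=O | starting material
13 | ethyl (4Z)-5-hydroxy-4-[4-methoxy-2,6-bis(methoxymethoxy)phenyl]-3-oxopent-4-enoate (enol of the gamma-formyl keto ester) | CCOC(=O)CC(=O)/C(=C\O)c1c(OCOC)cc(OC)cc1OCOC | intermediate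
14 | 4-hydroxy-5-[4-methoxy-2,6-bis(methoxymethoxy)phenyl]-2H-pyran-2-one | O=c1cc(O)c(-c2c(OCOC)cc(OC)cc2OCOC)co1 | intermediate
15 | 3-methylbut-2-enal | CC(C)=CC=O | starting material
16 | (3E)-5-[4-methoxy-2,6-bis(methoxymethoxy)phenyl]-3-(3-methylbut-2-en-1-ylidene)-2H-pyran-2,4(3H)-dione | CC(C)=C/C=C1/C(=O)OC=C(c2c(OCOC)cc(OC)cc2OCOC)C1=O | intermediate
17 | 8-[4-methoxy-2,6-bis(methoxymethoxy)phenyl]-2,2-dimethyl-2H,5H-pyrano[4,3-b]pyran-5-one | CC1(C)C=CC2=C(O1)C(c3c(OCOC)cc(OC)cc3OCOC)=COC2=O | intermediate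
18 | methyl propiolate | C#CC(=O)OC | starting material
19 | bridged 2-oxabicyclo[2.2.2]octa-5,7-dien-3-one from addition of 18 across C4a and C7 of 17 (racemic; the bicycle fixes the relative configuration of the two bridgeheads) | CC1(C)C=CC23C(=O)OC(C(C(=O)OC)=C2)C(c4c(OCOC)cc(OC)cc4OCOC)=C3O1 | intermediate
20 | methyl 8-[4-methoxy-2,6-bis(methoxymethoxy)phenyl]-2,2-dimethyl-2H-chromene-6-carboxylate | CC1(C)C=Cc2cc(C(=O)OC)cc(-c3c(OCOC)cc(OC)cc3OCOC)c2O1 | intermediate
21 | 1-[2,4-bis(benzyloxy)-6-hydroxyphenyl]ethan-1-one | CC(=O)c1c(O)cc(OCc2ccccc2)cc1OCc1ccccc1 | starting material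
22 | 1-[2,4-bis(benzyloxy)-6-hydroxyphenyl]-3-{8-[4-methoxy-2,6-bis(methoxymethoxy)phenyl]-2,2-dimethyl-2H-chromen-6-yl}propane-1,3-dione | CC1(C)C=Cc2cc(C(=O)CC(=O)c3c(O)cc(OCc4ccccc4)cc3OCc3ccccc3)cc(-c3c(OCOC)cc(OC)cc3OCOC)c2O1 | intermediate
23 | 5,7-bis(benzyloxy)-2-[8-(2,6-dihydroxy-4-methoxyphenyl)-2,2-dimethyl-2H-chromen-6-yl]-4H-chromen-4-one | CC1(C)C=Cc2cc(-c3cc(=O)c4c(OCc5ccccc5)cc(OCc5ccccc5)cc4o3)cc(-c3c(O)cc(OC)cc3O)c2O1 | intermediate
24 | 1-[4-(benzyloxy)phenyl]ethan-1-one | CC(=O)c1ccc(OCc2ccccc2)cc1 | starting material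
25 | diethyl carbonate | CCOC(=O)OCC | starting material
26 | ethyl 3-[4-(benzyloxy)phenyl]-3-oxopropanoate | CCOC(=O)CC(=O)c1ccc(OCc2ccccc2)cc1 | intermediate
27 | 1-[4-(benzyloxy)phenyl]-3-(3-{6-[5,7-bis(benzyloxy)-4-oxo-4H-chromen-2-yl]-2,2-dimethyl-2H-chromen-8-yl}-2,4-dihydroxy-6-methoxyphenyl)propane-1,3-dione | CC1(C)C=Cc2cc(-c3cc(=O)c4c(OCc5ccccc5)cc(OCc5ccccc5)cc4o3)cc(-c3c(O)cc(OC)c(C(=O)CC(=O)c4ccc(OCc5ccccc5)cc4)c3O)c2O1 | intermediate
28 | 8-{6-[5,7-bis(benzyloxy)-4-oxo-4H-chromen-2-yl]-2,2-dimethyl-2H-chromen-8-yl}-2-[4-(benzyloxy)phenyl]-7-hydroxy-5-methoxy-4H-chromen-4-one | CC1(C)C=Cc2cc(-c3cc(=O)c4c(OCc5ccccc5)cc(OCc5ccccc5)cc4o3)cc(-c3c(O)cc(OC)c4c(=O)cc(-c5ccc(OCc6ccccc6)cc5)oc34)c2O1 | intermediate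
29 | 8-[6-(5,7-dihydroxy-4-oxo-4H-chromen-2-yl)-2,2-dimethyl-2H-chromen-8-yl]-5,7-dihydroxy-2-(4-hydroxyphenyl)-4H-chromen-4-one (CNP0135272.0) | CC1(C)C=Cc2cc(-c3cc(=O)c4c(O)cc(O)cc4o3)cc(-c3c(O)cc(O)c4c(=O)cc(-c5ccc(O)cc5)oc34)c2O1 | target

Total step count: 12
Longest linear sequence: 11 steps (steps 1 to 9, 11 and 12; step 10 is a side branch)

Steps most likely to fail

1. Step 7 (Proposed new method).
- What may go wrong: the cycloaddition may be too slow at the fully substituted diene terminus, which lies next to a perpendicular, doubly ortho-substituted aryl group. At the temperature then needed, the 2H-pyran may open electrocyclically and drain away by hydrogen shift. The alkyne may also add across the 2H-pyran diene with loss of acetone, or the propiolate may polymerise.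
- Fallback (known chemistry only, from 3 back to 20): compound 3 is lithiated as in step 2 and aryllithium 5 is quenched with B(Oi-Pr)3 and aqueous NH4Cl to give [4-methoxy-2,6-bis(methoxymethoxy)phenyl]boronic acid F1. Separately, purchased methyl 3-bromo-4-hydroxybenzoate is O-alkylated with 3-chloro-3-methylbut-1-yne (K2CO3, KI, CuI cat., acetone, reflux) to methyl 3-bromo-4-[(2-methylbut-3-yn-2-yl)oxy]benzoate F2. Heating F2 in N,N-diethylaniline at 190 °C brings about aryl propargyl Claisen rearrangement, hydrogen shift and oxa-6pi closure at the only free ortho position, giving methyl 8-bromo-2,2-dimethyl-2H-chromene-6-carboxylate F3. Suzuki-Miyaura coupling of F1 with F3 (Pd(OAc)2, 2-dicyclohexylphosphino-2',6'-dimethoxybiphenyl, K3PO4, PhMe-H2O, 90 °C) then forms the biaryl bond and gives 20.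

2. Step 11.
- What may go wrong: the aroylketene may be consumed by dimerisation, acyl transfer may stall on the hindered hydroxyl oxygens, and prolonged heating may degrade the chromene by ring opening and hydrogen shift.
- Fallback (from 23 back to 28, replacing thermal acylation by palladium-catalysed carbonylation): one equivalent of N-iodosuccinimide (MeCN, 0 °C) should iodinate the free resorcinol ring, the most electron-rich arene, at one of its two equivalent positions. This gives 5,7-bis(benzyloxy)-2-[8-(2,6-dihydroxy-3-iodo-4-methoxyphenyl)-2,2-dimethyl-2H-chromen-6-yl]-4H-chromen-4-one F4. Carbonylative Sonogashira coupling with purchased 1-(benzyloxy)-4-ethynylbenzene (PdCl2(PPh3)2, CO balloon, Et2NH, DMF, 60 to 100 °C) gives the o-hydroxyaryl ynone 1-(3-{6-[5,7-bis(benzyloxy)-4-oxo-4H-chromen-2-yl]-2,2-dimethyl-2H-chromen-8-yl}-2,4-dihydroxy-6-methoxyphenyl)-3-[4-(benzyloxy)phenyl]prop-2-yn-1-one F5. In the same flask F5 undergoes amine-mediated 6-endo cyclisation through its only ortho hydroxyl to 28.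

3. Step 12.
- What may go wrong: HCl or BCl3 may add to the C3-C4 alkene or ionise the tertiary allylic C2-O1 bond of the chromene, and benzyl cations may alkylate the phloroglucinol rings.
- Fallback (from 28 back to 29): the logic of the cleavage is inverted, with nucleophilic attack on the alkyl carbons in a basic medium in place of electrophilic activation of the ether oxygens. NaSEt (excess, DMF, 100 °C) should remove by SN2 attack the three benzyl groups, all attached to phenoxide leaving groups conjugated with a chromone carbonyl. This gives 8-[6-(5,7-dihydroxy-4-oxo-4H-chromen-2-yl)-2,2-dimethyl-2H-chromen-8-yl]-7-hydroxy-2-(4-hydroxyphenyl)-5-methoxy-4H-chromen-4-one F6. The remaining peri methyl ether is then cleaved with the mild chelating reagent MgI2·OEt2 (THF, 60 °C) to give 29.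

Further compounds
F1 | step 7 | [4-methoxy-2,6-bis(methoxymethoxy)phenyl]boronic acid | OB(O)c1c(OCOC)cc(OC)cc1OCOC
F2 | step 7 | methyl 3-bromo-4-[(2-methylbut-3-yn-2-yl)oxy]benzoate | COC(=O)c1ccc(OC(C)(C)C#C)c(Br)c1
F3 | step 7 | methyl 8-bromo-2,2-dimethyl-2H-chromene-6-carboxylate | CC1(C)C=Cc2cc(C(=O)OC)cc(Br)c2O1
F4 | step 11 | 5,7-bis(benzyloxy)-2-[8-(2,6-dihydroxy-3-iodo-4-methoxyphenyl)-2,2-dimethyl-2H-chromen-6-yl]-4H-chromen-4-one | CC1(C)C=Cc2cc(-c3cc(=O)c4c(OCc5ccccc5)cc(OCc5ccccc5)cc4o3)cc(-c3c(O)cc(OC)c(I)c3O)c2O1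
F5 | step 11 | 1-(3-{6-[5,7-bis(benzyloxy)-4-oxo-4H-chromen-2-yl]-2,2-dimethyl-2H-chromen-8-yl}-2,4-dihydroxy-6-methoxyphenyl)-3-[4-(benzyloxy)phenyl]prop-2-yn-1-one | CC1(C)C=Cc2cc(-c3cc(=O)c4c(OCc5ccccc5)cc(OCc5ccccc5)cc4o3)cc(-c3c(O)cc(OC)c(C(=O)C#Cc4ccc(OCc5ccccc5)cc4)c3O)c2O1
F6 | step 12 | 8-[6-(5,7-dihydroxy-4-oxo-4H-chromen-2-yl)-2,2-dimethyl-2H-chromen-8-yl]-7-hydroxy-2-(4-hydroxyphenyl)-5-methoxy-4H-chromen-4-one | CC1(C)C=Cc2cc(-c3cc(=O)c4c(O)cc(O)cc4o3)cc(-c3c(O)cc(OC)c4c(=O)cc(-c5ccc(O)cc5)oc34)c2O1
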